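A direct plan would build the acyclic C3-carbinol (2E,4E)-dienoate A1, in which a four-carbon tether links the diene to the C9=C10 alkene, and would close rings A and B together by a thermal intramolecular Diels–Alder reaction to the 3β-hydroxylabd-6-en-17-oate A2. Deoxygenation to the labd-6-en-17-oate A3, a shift of the alkene into conjugation and ester cleavage would follow. Its weakest steps would be these:
(a) The cycloaddition: an unactivated trisubstituted dienophile at about 200 °C would have to give trans fusion and one π-face, so C5, C9 and C10 would all rest on the conformational preference of one remote carbinol, on material that has already cost many steps.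
(b) The enantioselective ketone reduction that would create the C3 carbinol and the two-step radical deoxygenation that would remove it again: three steps that leave nothing in the target.
(c) The base-mediated shift of the 6-ene to the 7-position: the place of the alkene would rest on an equilibrium, next to the C9 centre, late in the sequence.

**Plan of the new route**
The retrosynthesis cuts C9–C10 (closure of ring B) and then C7–C8 (union of a C11 ring A aldehyde with a C9 ynoate that carries the side chain). Ring A is bought as a cyclohexenone and receives C5 by a reduction/Johnson–Claisen pair; ring B is closed last. The enabling feature is the C8 carboxyl on the C7=C8 alkene of ring B: it makes C9 the β-carbon of an acrylate bonded directly to the quaternary C10. A tertiary C10 radical on ring A can therefore close ring B by 6-endo addition, and the C7 oxygen left by the fragment union then leaves to restore C7=C8. No C3 oxygen is ever made, the ring fusion is set by the adjacent C5 centre and the axial C4 methyl instead of a remote group, and the alkene is placed by elimination, not by equilibration.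

Key step: step 9

Remark: labdane numbering (C1–C20) is used for all intermediates; the S oxazaborolidine is assumed to give the 1R alcohol, as with other 2-substituted cyclohex-2-enones (the enantiomeric catalyst would be used otherwise).

Step 1
Reactants: 1 2,4,4-trimethylcyclohex-2-en-1-one
Product: 2 (1R)-2,4,4-trimethylcyclohex-2-en-1-ol
Conditions: (S)-1-methyl-3,3-diphenyltetrahydro-1H,3H-pyrrolo[1,2-c][1,3,2]oxazaborole (0.1 equiv), BH3·SMe2 (0.7 equiv), THF, −20 °C; MeOH quench
Reagents that add atoms: none
Why: Corey–Bakshi–Shibata reduction; the ketone binds the oxazaborolidine with its 2-methylvinyl side as the large group, so the S catalyst should deliver hydride to the face that gives the 1R allylic alcohol, the only stereocentre of the route set by reagent control.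

Step 2
Reactants: 2 (1R)-2,4,4-trimethylcyclohex-2-en-1-ol
Product: 4 ethyl 2-[(1S)-2,6,6-trimethylcyclohex-2-en-1-yl]acetate, via mixed ketene acetal 3 (not isolated)
Conditions: MeC(OEt)3 (6 equiv), EtCO2H (0.1 equiv), 140 °C, EtOH distilled off
Reagents that add atoms: triethyl orthoacetate, CC(OCC)(OCC)OCC
Why: Johnson–Claisen rearrangement; the ketene acetal on the C1 oxygen delivers its CH2 carbon suprafacially to C5 on the ring face that carried the C–O bond, so the carbinol configuration is transferred to C5 (S) while the alkene moves to C1=C10.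

Step 3
Reactants: 4 ethyl 2-[(1S)-2,6,6-trimethylcyclohex-2-en-1-yl]acetate
Product: 5 2-[(1S)-2,6,6-trimethylcyclohex-2-en-1-yl]acetaldehyde
Conditions: i-Bu2AlH (1.05 equiv), CH2Cl2, −78 °C; aq. potassium sodium tartrate
Reagents that add atoms: none
Why: Partial reduction of the ester stops at the aluminium hemiacetal at −78 °C and gives the C7 aldehyde on work-up; C5 is β to the carbonyl and cannot epimerise.

Step 4
Reactants: 6 geranyl acetate
Product: 8 (2E)-3-methyl-6-oxohex-2-en-1-yl acetate, via 6,7-epoxide 7 (not isolated)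
Conditions: 3-ClC6H4CO3H (1.0 equiv), CH2Cl2, 0 °C; then H5IO6 (1.1 equiv), THF/H2O, 0 °C
Reagents that add atoms: 3-chloroperbenzoic acid, OOC(=O)c1cccc(Cl)c1
Why: Prilezhaev epoxidation is selective for the electron-rich distal alkene over the alkene that bears the allylic acetate, and periodic acid hydrolyses the epoxide and cleaves the glycol to the aldehyde (C9) and acetone, leaving the 13E alkene untouched.

Step 5
Reactants: 8 (2E)-3-methyl-6-oxohex-2-en-1-yl acetate
Product: 9 (2E)-3-methylhept-2-en-6-yn-1-ol
Conditions: MeC(O)C(N2)P(O)(OMe)2 (1.3 equiv), K2CO3 (2.5 equiv), MeOH, 0 °C → rt, 16 h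
Reagents that add atoms: dimethyl (1-diazo-2-oxopropyl)phosphonate, CC(=O)C(=[N+]=[N-])P(=O)(OC)OC
Why: Ohira–Bestmann (Seyferth–Gilbert) homologation converts the aldehyde into the terminal alkyne (new carbon = C8) through the alkylidene carbene, and the same methanolic carbonate removes the acetate so that one defined alkynol results.

Step 6
Reactants: 9 (2E)-3-methylhept-2-en-6-yn-1-ol
Product: 12 methyl (6E)-8-hydroxy-6-methyloct-6-en-2-ynoate, via trimethylsilyl ether 10 (not isolated), via silylated ynoate 11 (not isolated)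
Conditions: n-BuLi (1.0 equiv), THF, −78 °C; Me3SiCl (1.05 equiv), → 0 °C; n-BuLi (1.05 equiv), −78 °C; ClCO2Me (1.2 equiv); then 1 M HCl, rt
Reagents that add atoms: methyl chloroformate, COC(=O)Cl
Why: Transient O-silylation leaves the lithium acetylide as the only nucleophile for C-acylation by the chloroformate (C17), and dilute acid then hydrolyses the labile primary trimethylsilyl ether.

Step 7
Reactants: 12 methyl (6E)-8-hydroxy-6-methyloct-6-en-2-ynoate; 5 2-[(1S)-2,6,6-trimethylcyclohex-2-en-1-yl]acetaldehyde
Product: 14 methyl (2Z,6E)-8-hydroxy-2-{1-hydroxy-2-[(1S)-2,6,6-trimethylcyclohex-2-en-1-yl]ethyl}-6-methylocta-2,6-dienoate (both C7 epimers), via vinylalane 13 (not isolated)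
Conditions: 12, i-Bu2AlH (1.0 equiv), THF, 0 °C; then i-Bu2AlH (1.3 equiv)/N-methylmorpholine N-oxide (2 equiv), 0 °C, 3 h; then 5 (0.9 equiv), 0 °C → rt; aq. potassium sodium tartrate
Reagents that add atoms: none
Why: Vinylalumination (reductive Morita–Baylis–Hillman-type aldol): syn hydroalumination of the ynoate puts hydride on C9 and aluminium on C8, and the vinylalane adds to the aldehyde with retention to form C7–C8, so C11 stays cis to the ester (2Z); the C7 carbinol forms as a mixture that is erased in step 9.

Step 8
Reactants: 14 methyl (2Z,6E)-8-hydroxy-2-{1-hydroxy-2-[(1S)-2,6,6-trimethylcyclohex-2-en-1-yl]ethyl}-6-methylocta-2,6-dienoate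
Product: 15 methyl (2Z,6E)-8-acetoxy-2-{1-acetoxy-2-[(1S)-2,6,6-trimethylcyclohex-2-en-1-yl]ethyl}-6-methylocta-2,6-dienoate
Conditions: Ac2O (4 equiv), pyridine, 4-(dimethylamino)pyridine (0.1 equiv), CH2Cl2, 0 °C → rt
Reagents that add atoms: acetic anhydride, CC(=O)OC(C)=O
Why: One acylation serves two ends: the C7 acetate becomes the leaving group of the later E1cB step and the C15 acetate lowers the reactivity of the 13-alkene towards hydrogen-atom transfer and radical addition.

Step 9
Reactants: 15 methyl (2Z,6E)-8-acetoxy-2-{1-acetoxy-2-[(1S)-2,6,6-trimethylcyclohex-2-en-1-yl]ethyl}-6-methylocta-2,6-dienoate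
Product: 17 methyl 15-acetoxylabda-7,13E-dien-17-oate (5S,9R,10S), via saturated 7-acetoxy ester 16 (not isolated)
Conditions: Fe(acac)3 (0.5 equiv), PhSiH3 (3 equiv), EtOH/(CH2OH)2 5:1 (0.02 M), 60 °C; crude filtered through silica; then DBU (3 equiv), CH2Cl2, rt
Reagents that add atoms: none
Why: The iron hydride formed from Fe(acac)3 and PhSiH3 transfers a hydrogen atom to C1 of the electron-rich ring alkene and leaves the tertiary C10 radical, which adds 6-endo-trig to C9, the β-carbon of the tethered acrylate, and closes ring B through the C9–C10 bond; the ester-stabilised C8 radical is then reduced and protonated (or loses acetate directly), and DBU completes the E1cB loss of the C7 acetate to give the C7=C8 ester. The closest known reaction type is the iron-mediated hydrogen-atom-transfer reductive olefin coupling in its intramolecular form, as used in radical polyene bicyclisations that end on an unsaturated ester. Ring A is already present, so ring B closes in the fused mode on the preformed cyclohexyl radical through a chair transition state. C10 is set by the C5 stereocentre: the C6 arm is equatorial and the axial C4 methyl blocks the face that would give the cis-fused ring, so C9 bonds trans to the C5 arm (10β-methyl); C9 is set by the 2Z acrylate geometry, which places C11 trans to C7 and hence equatorial (9α-H). The step needs hydrogen-atom transfer at the ring alkene only and endo over exo closure: the acrylate is too electron-poor to accept the hydrogen atom, the 13-alkene is deactivated by its allylic acetate, and attack at C8 would be a contra-polar 5-exo addition to a fully substituted carbon. Because the C7 oxygen is the only leaving group β to the ester, the alkene can appear only at C7=C8, and the C7 and C8 epimers of the intermediate converge.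

Step 10
Reactants: 17 methyl 15-acetoxylabda-7,13E-dien-17-oate
Product: 18 15-hydroxylabda-7,13E-dien-17-oic acid
Conditions: KOH (10 equiv), MeOH/H2O 4:1, 70 °C; then 1 M HCl to pH 3
Reagents that add atoms: potassium hydroxide, [K+].[OH-]
Why: Saponification cleaves the hindered conjugated methyl ester and the acetate together; H9 is not acidified by the ester (the C9 anion would be cross-conjugated), so C9 and the C7=C8 position should hold.

Step 11
Reactants: 18 15-hydroxylabda-7,13E-dien-17-oic acid
Product: 19 15-(isobutyryloxy)labda-7,13E-dien-17-oic acid (target, 5S,9R,10S)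
Conditions: (i-PrCO)2O (3 equiv), pyridine, 4-(dimethylamino)pyridine (0.1 equiv), CH2Cl2, 0 °C → rt; then H2O/THF, NaHCO3, rt; 0.5 M HCl
Reagents that add atoms: isobutyric anhydride, CC(C)C(=O)OC(=O)C(C)C
Why: Nucleophile-catalysed O-acylation of the primary allylic alcohol; any mixed anhydride formed at the hindered C17 carboxyl is hydrolysed in the aqueous stage, so only the C15 ester remains.

**Compound list**

1 | 2,4,4-trimethylcyclohex-2-en-1-one | CC1=CC(C)(C)CCC1=O | starting material
2 | (1R)-2,4,4-trimethylcyclohex-2-en-1-ol | CC1=CC(C)(C)CC[C@H]1O | intermediate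
3 | 1-ethoxy-1-{[(1R)-2,4,4-trimethylcyclohex-2-en-1-yl]oxy}ethene (mixed ketene acetal) | CC1=CC(C)(C)CC[C@H]1OC(=C)OCC | intermediate
4 | ethyl 2-[(1S)-2,6,6-trimethylcyclohex-2-en-1-yl]acetate | CCOC(=O)C[C@@H]1C(C)=CCCC1(C)C | intermediate
5 | 2-[(1S)-2,6,6-trimethylcyclohex-2-en-1-yl]acetaldehyde | O=CC[C@@H]1C(C)=CCCC1(C)C | intermediate
6 | geranyl acetate, (2E)-3,7-dimethylocta-2,6-dien-1-yl acetate | CC(C)=CCC/C(C)=C/COC(C)=O | starting material
7 | (2E)-5-(3,3-dimethyloxiran-2-yl)-3-methylpent-2-en-1-yl acetate (6,7-epoxide, racemic) | CC1(C)OC1CC/C(C)=C/COC(C)=O | intermediate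
8 | (2E)-3-methyl-6-oxohex-2-en-1-yl acetate | O=CCC/C(C)=C/COC(C)=O | intermediate
9 | (2E)-3-methylhept-2-en-6-yn-1-ol | C#CCC/C(C)=C/CO | intermediate
10 | trimethyl{[(2E)-3-methylhept-2-en-6-yn-1-yl]oxy}silane | C#CCC/C(C)=C/CO[Si](C)(C)C | intermediate
11 | methyl (6E)-6-methyl-8-[(trimethylsilyl)oxy]oct-6-en-2-ynoate | COC(=O)C#CCC/C(C)=C/CO[Si](C)(C)C | intermediate
12 | methyl (6E)-8-hydroxy-6-methyloct-6-en-2-ynoate | COC(=O)C#CCC/C(C)=C/CO | intermediate
13 | methyl (2E,6E)-2-(diisobutylalumanyl)-8-[(diisobutylalumanyl)oxy]-6-methylocta-2,6-dienoate (vinylalane) | COC(=O)/C(=C\CC/C(C)=C/CO[Al](CC(C)C)CC(C)C)[Al](CC(C)C)CC(C)C | intermediate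
14 | methyl (2Z,6E)-8-hydroxy-2-{1-hydroxy-2-[(1S)-2,6,6-trimethylcyclohex-2-en-1-yl]ethyl}-6-methylocta-2,6-dienoate (both C7 epimers) | COC(=O)/C(=C\CC/C(C)=C/CO)C(O)C[C@@H]1C(C)=CCCC1(C)C | intermediate
15 | methyl (2Z,6E)-8-acetoxy-2-{1-acetoxy-2-[(1S)-2,6,6-trimethylcyclohex-2-en-1-yl]ethyl}-6-methylocta-2,6-dienoate (both C7 epimers) | COC(=O)/C(=C\CC/C(C)=C/COC(C)=O)C(OC(C)=O)C[C@@H]1C(C)=CCCC1(C)C | intermediate
16 | methyl 7,15-diacetoxylabd-13E-en-17-oate (5α-H, 9α-H, 10β-CH3; C7 and C8 epimers) | C/C(=C\COC(C)=O)CC[C@H]1C(C(=O)OC)C(OC(C)=O)C[C@H]2C(C)(C)CCC[C@]12C | intermediate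
17 | methyl 15-acetoxylabda-7,13E-dien-17-oate (5S,9R,10S) | C/C(=C\COC(C)=O)CC[C@H]1C(C(=O)OC)=CC[C@H]2C(C)(C)CCC[C@]12C | intermediate
18 | 15-hydroxylabda-7,13E-dien-17-oic acid (5S,9R,10S) | C/C(=C\CO)CC[C@H]1C(C(=O)O)=CC[C@H]2C(C)(C)CCC[C@]12C | intermediate
19 | 15-(isobutyryloxy)labda-7,13E-dien-17-oic acid (5S,9R,10S) | C/C(=C\COC(=O)C(C)C)CC[C@H]1C(C(=O)O)=CC[C@H]2C(C)(C)CCC[C@]12C | target

**Step count**
Total: 11 steps. Longest linear sequence: 8 steps (steps 4–11; the ring A branch, steps 1–3 and 7–11, is equally long).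

**Steps most likely to fail**

Step 9. The hydrogen atom may be transferred to the side-chain alkene instead of the ring alkene, the C10 radical may be reduced before it closes ring B, or the C8 radical may add onward to the 13-alkene before it is reduced. The fallback sets out from 15 and comes back at 17; it generates the C10 radical by epoxide opening with a reagent that also traps the C8 radical at once. 15 would be epoxidised with 3-ClC6H4CO3H (CH2Cl2, 0 °C) at the more electron-rich ring alkene to methyl (2Z,6E)-8-acetoxy-2-{1-acetoxy-2-[(2S)-1,3,3-trimethyl-7-oxabicyclo[4.1.0]heptan-2-yl]ethyl}-6-methylocta-2,6-dienoate F1. Cp2TiCl (trivalent titanium, from Cp2TiCl2 and Mn dust, THF, rt, excess) would open the epoxide to the tertiary C10 radical. This would cyclise in the same 6-endo mode, and the titanium enolate formed from the C8 radical would expel the C7 acetate to give methyl 15-acetoxy-1ξ-hydroxylabda-7,13E-dien-17-oate F2. The C1 hydroxyl would then be removed by Barton–McCombie deoxygenation through the 1-O-(imidazol-1-ylcarbonothioyl) derivative F3 (1,1'-thiocarbonyldiimidazole, then Bu3SnH, AIBN, toluene, 110 °C) to give 17.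

Step 7. The vinylalane may lose its geometry through the allenoate, or residual hydride may reduce the aldehyde. The fallback sets out from 12 (with 5) and comes back at 14; it forms the C7–C8 bond by a chromium-mediated coupling. Syn hydrostannation of 12 (Bu3SnH, Pd(PPh3)4, zerovalent palladium, THF) would give methyl (2E,6E)-8-hydroxy-6-methyl-2-(tributylstannyl)octa-2,6-dienoate F4. Iododestannylation (I2, CH2Cl2, 0 °C) would give methyl (2E,6E)-8-hydroxy-2-iodo-6-methylocta-2,6-dienoate F5 with retention. Nozaki–Hiyama–Kishi coupling of F5 with 5 (CrCl2, divalent chromium, with catalytic NiCl2, DMF, rt) would give 14 with the same 2Z geometry.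

Step 2. Ionisation or dehydration of the allylic alcohol under hot, weakly acidic conditions may erode the transfer of chirality, or bond formation at the hindered C5 may be slow. The fallback sets out from 2 and comes back at 4; it runs the sigmatropic step on an enolate-derived silyl ketene acetal. 2 would be acetylated (Ac2O, pyridine) to (1R)-2,4,4-trimethylcyclohex-2-en-1-yl acetate F6. Ireland–Claisen rearrangement (LiN(i-Pr)2, Me3SiCl, THF, −78 °C → 60 °C; aqueous work-up) would give 2-[(1S)-2,6,6-trimethylcyclohex-2-en-1-yl]acetic acid F7 with the same suprafacial transfer. Esterification (EtI, K2CO3, DMF) would give 4.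

**Further compounds**

F1 | step 9 | methyl (2Z,6E)-8-acetoxy-2-{1-acetoxy-2-[(2S)-1,3,3-trimethyl-7-oxabicyclo[4.1.0]heptan-2-yl]ethyl}-6-methylocta-2,6-dienoate | COC(=O)/C(=C\CC/C(C)=C/COC(C)=O)C(OC(C)=O)C[C@@H]1C2(C)OC2CCC1(C)C
F2 | step 9 | methyl 15-acetoxy-1ξ-hydroxylabda-7,13E-dien-17-oate | C/C(=C\COC(C)=O)CC[C@H]1C(C(=O)OC)=CC[C@H]2C(C)(C)CCC(O)[C@]12C
F3 | step 9 | methyl 15-acetoxy-1ξ-[(1H-imidazol-1-ylcarbonothioyl)oxy]labda-7,13E-dien-17-oate | C/C(=C\COC(C)=O)CC[C@H]1C(C(=O)OC)=CC[C@H]2C(C)(C)CCC(OC(=S)n3ccnc3)[C@]12C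
F4 | step 7 | methyl (2E,6E)-8-hydroxy-6-methyl-2-(tributylstannyl)octa-2,6-dienoate | COC(=O)/C(=C\CC/C(C)=C/CO)[Sn](CCCC)(CCCC)CCCC
F5 | step 7 | methyl (2E,6E)-8-hydroxy-2-iodo-6-methylocta-2,6-dienoate | COC(=O)/C(I)=C\CC/C(C)=C/CO
F6 | step 2 | (1R)-2,4,4-trimethylcyclohex-2-en-1-yl acetate | CC1=CC(C)(C)CC[C@H]1OC(C)=O
F7 | step 2 | 2-[(1S)-2,6,6-trimethylcyclohex-2-en-1-yl]acetic acid | OC(=O)C[C@@H]1C(C)=CCCC1(C)C
A1 | direct plan | 2-(trimethylsilyl)ethyl (2E,4E,7S,10E,14E)-7-hydroxy-6,6,10,14-tetramethyl-16-[(2-methylpropanoyl)oxy]hexadeca-2,4,10,14-tetraenoate | C/C(=C\COC(=O)C(C)C)CC/C=C(\C)CC[C@H](O)C(C)(C)/C=C/C=C/C(=O)OCC[Si](C)(C)C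
A2 | direct plan | 2-(trimethylsilyl)ethyl 3β-hydroxy-15-(isobutyryloxy)labda-6,13E-dien-17-oate | C/C(=C\COC(=O)C(C)C)CC[C@H]1[C@@H](C(=O)OCC[Si](C)(C)C)C=C[C@H]2C(C)(C)[C@@H](O)CC[C@]12C
A3 | direct plan | 2-(trimethylsilyl)ethyl 15-(isobutyryloxy)labda-6,13E-dien-17-oate | C/C(=C\COC(=O)C(C)C)CC[C@H]1[C@@H](C(=O)OCC[Si](C)(C)C)C=C[C@H]2C(C)(C)CCC[C@]12C
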